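The earlier runs and the new flask come from a simulation from invented constants.

**The pair.** A closed, stirred vessel with 10 mM of substrate at −20 °C has been run before: teal. Oak repeats it with 0.22 mol% of free catalyst against 0.17 mol%, and is read at 15 h.

all flasks: substrate 10 mM
- ochre: free catalyst 0.11 mol%; temperature −40 °C; run made earlier
- teal: free catalyst 0.17 mol%; temperature −20 °C; run made earlier
- larch: free catalyst 0.22 mol%; temperature −35 °C; time 15 h
- maple: free catalyst 0.22 mol%; temperature −5 °C; time 15 h
- oak: free catalyst 0.22 mol%; temperature −20 °C; time 15 h
- cedar: free catalyst 0.22 mol%; at −35 °C until 10 h, from then on at −5 °C; time 15 h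

| run | time / h | target / % |
|---|---|---|
| ochre | 1.00 | 0 |
| ochre | 2.00 | 2 |
| ochre | 3.00 | 0 |
| ochre | 6.00 | 4 |
| ochre | 12.0 | 6 |
| teal | 1.33 | 17 |
| teal | 2.50 | 22 |
| teal | 4.00 | 20 |
| teal | 5.00 | 25 |
| teal | 6.00 | 24 |

(readings scatter by 2 percentage points)

- percentages count the substrate that a species holds: one side product counts as two
- on the list of suspects stand: substrate + free catalyst -> catalyst intermediate; catalyst intermediate -> free catalyst + target; free catalyst <-> dormant form; 2 free catalyst -> spent catalyst; substrate + target -> side product

* the flask with the highest amount of target, in percent of the substrate charged ("all alike" if they lie within 1.5 percentage points) (larch / maple / oak / cedar / all alike)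
* final target, as a percentage of the substrate charged, in larch
* final target, as a percentage of the substrate charged, in maple
* final target, as a percentage of the substrate charged, in oak
* final target, as a percentage of the substrate charged, in cedar

**Flat target.** Teal reads 17 % at 1.33 h, then its readings gain 2 percentage points between 2.50 h and 6.00 h, far slower than the opening rise. The readings from 2.50 h on average 22.8 %, each with a scatter of 2 points. A flat target may be a balance, with the catalyst making target while substrate and target together go to side product. Making goes with the catalyst, and at a given substrate the loss goes with the target standing, so on this reading the flat level at one temperature scales with the loading.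

**Standing turnover.** Teal's plateau reading over its catalyst charge gives 134. This is the standing turnover: moles of target standing per mole of free catalyst charged, a turnover number read on a plateau. Oak then needs a correction to teal for its extra catalyst, 6.7 points, which puts oak near 29.4 %. This reckoning stays with oak, the flask sharing teal's temperature, and it takes the flat level to last from 6.00 h to 15 h.

**The forecast.** It reads teal's stall otherwise, “so the catalyst dies”, and gives 27 % for larch, 17 % for maple, 28 % for oak and 34 % for cedar, with cedar highest. Its oak lies 1.4 points below the reckoning here.

**The flasks.** The highest is oak, at 30.0 %, against 22.3 % in cedar, 20.9 % in larch and 19.5 % in maple. Oak's standing turnover comes to 136, beside the 134 read off teal.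

    substrate + free catalyst → catalyst intermediate (k = 430 M⁻¹ min⁻¹, Ea = 35.0 kJ mol⁻¹)
    catalyst intermediate → free catalyst + target (k = 2.30 min⁻¹, Ea = 76.0 kJ mol⁻¹)
    free catalyst ⇌ dormant form (K = 1.30, k = 0.00200 min⁻¹, Ea = 76.0 kJ mol⁻¹, ΔH = 0 kJ mol⁻¹)
    2 free catalyst → spent catalyst (k = 140 M⁻¹ min⁻¹, Ea = 42.0 kJ mol⁻¹)
    substrate + target → side product (k = 0.970 M⁻¹ min⁻¹, Ea = 50.0 kJ mol⁻¹)
    (constants at −20 °C)

**The neighbour.** Cedar's standing turnover is 101. The neighbouring flask is cedar with 0.088 mol% of free catalyst. Scaling cedar's target by the loading gives 8.90 % for it, and that flask holds 8.64 % at 15.0 h, which is 98.2 per catalyst charged, with 10 % of its substrate still there.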